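## Retrosynthetic overview

1. Target 24 ⇐ 22: the α-methylene lactone is carried as its ethanethiol adduct and unmasked last, after C8 tigloylation and C3 desilylation of macrocycle 19.
2. Key disconnection C1–C10: the ten-membered carbocycle (second and last ring) closes by an intramolecular NHC benzoin. The C1 aldehyde of seco keto-aldehyde 18 becomes a Breslow acyl anion and attacks the C10 methyl ketone, creating the tertiary α-ketol.
3. C8–C9: an L-proline aldol of hydroxyacetone 16 onto lactone aldehyde 15 installs C8, C9 and the C10 ketone in one step.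
4. C6–C7 and the γ-lactone (first ring): an Evans syn-aldol of itaconate-derived imide 11 with (Z)-enal 7, then lactonisation.
5. Enal 7: asymmetric alkynylation of 1 with 2 (C3), syn-methylcupration (Z-C4=C5), then redox adjustment.

Assumptions: locants C1–C15 are those of the germacranolide target (C1 ketone, C4=C5, C6 lactone carbinol, C11–C13 lactone α-carbon, carbonyl and methylene). In steps 1 and 12 the ligand or catalyst antipode named is the one expected to give the drawn configuration, and its mirror image is used if the sense proves opposite.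

## Route

Step 1
Reactants: 1 3-[(tert-butyldimethylsilyl)oxy]propanal; 2 methyl propiolate
Product: 3 methyl (4S)-6-[(tert-butyldimethylsilyl)oxy]-4-hydroxyhex-2-ynoate
Conditions: Me2Zn (3 equiv), (R,R)-ProPhenol [2,6-bis{[(R)-2-(hydroxydiphenylmethyl)pyrrolidin-1-yl]methyl}-4-methylphenol, 20 mol %], Ph3PO (40 mol %), toluene, 4 °C
Reagents that add atoms: none
Why: Zinc–ProPhenol asymmetric alkynylation, in which the dinuclear zinc alkynylide adds to one face of the aldehyde and sets the future C3 carbinol as S.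

Step 2
Reactants: 3 methyl (4S)-6-[(tert-butyldimethylsilyl)oxy]-4-hydroxyhex-2-ynoate
Product: 4 methyl (4S)-4,6-bis[(tert-butyldimethylsilyl)oxy]hex-2-ynoate
Conditions: TBSCl, imidazole, DMF, 0 °C to rt
Reagents that add atoms: tert-butyldimethylsilyl chloride (TBSCl), SMILES CC(C)(C)[Si](C)(C)Cl
Why: Imidazole-promoted O-silylation of the propargylic alcohol; no stereocentre is touched.

Step 3
Reactants: 4 methyl (4S)-4,6-bis[(tert-butyldimethylsilyl)oxy]hex-2-ynoate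
Product: 5 methyl (2Z,4S)-4,6-bis[(tert-butyldimethylsilyl)oxy]-3-methylhex-2-enoate
Conditions: Me2CuLi (from MeLi and CuI), THF, −78 °C; aq NH4Cl at −78 °C
Reagents that add atoms: lithium dimethylcuprate (Me2CuLi), SMILES [Li+].C[Cu-]C
Why: syn-Carbocupration of the ynoate and protonation of the vinylcopper with retention put the new methyl cis to H, so the C3 chain and the ester are cis (Z-C4=C5 of the target).

Step 4
Reactants: 5 methyl (2Z,4S)-4,6-bis[(tert-butyldimethylsilyl)oxy]-3-methylhex-2-enoate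
Product: 6 (2Z,4S)-4,6-bis[(tert-butyldimethylsilyl)oxy]-3-methylhex-2-en-1-ol
Conditions: i-Bu2AlH (2.5 equiv), CH2Cl2, −78 °C
Reagents that add atoms: none
Why: 1,2-Reduction of the enoate by the aluminium hydride gives the allylic alcohol with the olefin geometry unchanged.

Step 5
Reactants: 6 (2Z,4S)-4,6-bis[(tert-butyldimethylsilyl)oxy]-3-methylhex-2-en-1-ol
Product: 7 (2Z,4S)-4,6-bis[(tert-butyldimethylsilyl)oxy]-3-methylhex-2-enal
Conditions: MnO2 (excess), CH2Cl2, rt, dark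
Reagents that add atoms: none
Why: Neutral MnO2 allylic oxidation gives the Z-enal without Z/E isomerisation (the nerol-to-neral case).

Step 6
Reactants: 8 itaconic anhydride; 9 (4S)-4-benzyl-1,3-oxazolidin-2-one
Product: 11 methyl 4-[(4S)-4-benzyl-2-oxo-1,3-oxazolidin-3-yl]-2-methylidene-4-oxobutanoate, via lithium carboxylate 10 (not isolated)
Conditions: 9, n-BuLi, THF, −78 °C; 8, −78 °C; then MeI, DMF, −78 °C to rt
Reagents that add atoms: iodomethane (MeI), SMILES CI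
Why: N-Acylation of the lithiated Evans auxiliary by opening the anhydride at its non-conjugated carbonyl (fast at −78 °C, which outruns base isomerisation to citraconate), followed by SN2 O-methylation of the carboxylate.

Step 7
Reactants: 11 methyl 4-[(4S)-4-benzyl-2-oxo-1,3-oxazolidin-3-yl]-2-methylidene-4-oxobutanoate; 7 (2Z,4S)-4,6-bis[(tert-butyldimethylsilyl)oxy]-3-methylhex-2-enal
Product: 13 (4S)-4-benzyl-3-{[(2R,3S)-2-[(1Z,3S)-3-[(tert-butyldimethylsilyl)oxy]-5-hydroxy-2-methylpent-1-en-1-yl]-4-methylidene-5-oxooxolan-3-yl]carbonyl}-1,3-oxazolidin-2-one, via syn-aldol adduct 12 (not isolated)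
Conditions: 11, Bu2BOTf, i-Pr2NEt, CH2Cl2, −78 to 0 °C; 7, −78 to −20 °C; MeOH quench; then camphor-10-sulfonic acid (0.2 equiv), MeOH–CH2Cl2, 0 °C to rt
Reagents that add atoms: none
Why: Evans syn-aldol through the Z-boron enolate and a Zimmerman–Traxler chair, where the (4S)-benzyl auxiliary fixes C6 as R and C7 as S; acid then lactonises the γ-hydroxy acrylate to the 6,7-trans α-methylene-γ-butyrolactone and methanolysis removes only the primary TBS ether.

Step 8
Reactants: 13 (4S)-4-benzyl-3-{[(2R,3S)-2-[(1Z,3S)-3-[(tert-butyldimethylsilyl)oxy]-5-hydroxy-2-methylpent-1-en-1-yl]-4-methylidene-5-oxooxolan-3-yl]carbonyl}-1,3-oxazolidin-2-one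
Product: 14 S-ethyl (2R,3S,4S)-2-[(1Z,3S)-3-[(tert-butyldimethylsilyl)oxy]-5-hydroxy-2-methylpent-1-en-1-yl]-4-[(ethylsulfanyl)methyl]-5-oxooxolane-3-carbothioate
Conditions: EtSH (6 equiv), n-BuLi (0.3 equiv), THF, 0 °C
Reagents that add atoms: ethanethiol (EtSH), SMILES CCS
Why: Lithium thiolate transacylation of the N-acyloxazolidinone gives the thioester (auxiliary recovered), and thia-Michael addition masks the α-methylene lactone (reversible thiol protection); C11 is set under equilibrating conditions (drawn trans to C7) and is erased in step 15.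

Step 9
Reactants: 14 S-ethyl (2R,3S,4S)-2-[(1Z,3S)-3-[(tert-butyldimethylsilyl)oxy]-5-hydroxy-2-methylpent-1-en-1-yl]-4-[(ethylsulfanyl)methyl]-5-oxooxolane-3-carbothioate
Product: 15 (2R,3S,4S)-2-[(1Z,3S)-3-[(tert-butyldimethylsilyl)oxy]-5-hydroxy-2-methylpent-1-en-1-yl]-4-[(ethylsulfanyl)methyl]-5-oxooxolane-3-carbaldehyde
Conditions: Et3SiH (3 equiv), 10% Pd/C (10–20 mol %), acetone, rt
Reagents that add atoms: none
Why: Fukuyama reduction converts only the thioester into the C8 aldehyde; C7 is now epimerisable, but the 6,7-trans arrangement already present is the thermodynamic one.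

Step 10
Reactants: 15 (2R,3S,4S)-2-[(1Z,3S)-3-[(tert-butyldimethylsilyl)oxy]-5-hydroxy-2-methylpent-1-en-1-yl]-4-[(ethylsulfanyl)methyl]-5-oxooxolane-3-carbaldehyde; 16 hydroxyacetone
Product: 17 (3S,4R,5R)-5-[(1Z,3S)-3-[(tert-butyldimethylsilyl)oxy]-5-hydroxy-2-methylpent-1-en-1-yl]-4-[(1S,2S)-1,2-dihydroxy-3-oxobutyl]-3-[(ethylsulfanyl)methyl]oxolan-2-one
Conditions: 16 (10 equiv), L-proline (30 mol %), DMSO, rt, 48 h
Reagents that add atoms: none
Why: Proline-catalysed direct aldol of hydroxyacetone (List-type): the enamine forms at the hydroxylated carbon and the hydrogen-bonded chair transition state gives the anti-diol with catalyst-controlled 8S,9S configuration on this α-branched aldehyde.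

Step 11
Reactants: 17 (3S,4R,5R)-5-[(1Z,3S)-3-[(tert-butyldimethylsilyl)oxy]-5-hydroxy-2-methylpent-1-en-1-yl]-4-[(1S,2S)-1,2-dihydroxy-3-oxobutyl]-3-[(ethylsulfanyl)methyl]oxolan-2-one
Product: 18 (3S,4Z)-3-[(tert-butyldimethylsilyl)oxy]-5-[(2R,3R,4S)-3-[(1S,2S)-1,2-dihydroxy-3-oxobutyl]-4-[(ethylsulfanyl)methyl]-5-oxooxolan-2-yl]-4-methylpent-4-enal
Conditions: TEMPO (2,2,6,6-tetramethylpiperidin-1-oxyl, 0.2 equiv), PhI(OAc)2 (1.2 equiv), CH2Cl2, rt
Reagents that add atoms: none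
Why: TEMPO/PhI(OAc)2 oxidation, in which the bulky oxoammonium oxidises only the primary C1 alcohol and leaves the secondary diol, the sulfide and the olefin alone.

Step 12
Reactants: 18 (3S,4Z)-3-[(tert-butyldimethylsilyl)oxy]-5-[(2R,3R,4S)-3-[(1S,2S)-1,2-dihydroxy-3-oxobutyl]-4-[(ethylsulfanyl)methyl]-5-oxooxolan-2-yl]-4-methylpent-4-enal
Product: 19 (3S,3aR,4S,5S,6S,9S,10Z,11aR)-9-[(tert-butyldimethylsilyl)oxy]-3-[(ethylsulfanyl)methyl]-4,5,6-trihydroxy-6,10-dimethyl-3a,4,5,6,8,9-hexahydrocyclodeca[b]furan-2,7(3H,11aH)-dione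
Conditions: (5aS,10bR)-2-(pentafluorophenyl)-5a,10b-dihydro-4H,6H-indeno[2,1-b][1,2,4]triazolo[4,3-d][1,4]oxazin-2-ium tetrafluoroborate (30 mol %), i-Pr2NEt (30 mol %), toluene, 40 °C, syringe-pump addition to 2 mM
Reagents that add atoms: none
Why: Proposed new method: the triazolylidene adds to the unhindered C1 aldehyde to give the Breslow acyl anion equivalent, which attacks the C10 methyl ketone across the chain pre-folded by the Z-olefin and trans-lactone (aldehyde homo-benzoin is reversible and suppressed at 2 mM), while the chiral aminoindanol carbene and hydrogen bonding from C9–OH to the ketone direct attack to the face giving 10S; the closest known reaction type is the NHC-catalysed intramolecular crossed aldehyde–ketone benzoin that forms five- and six-membered tertiary acyloins.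

Step 13
Reactants: 19 (3S,3aR,4S,5S,6S,9S,10Z,11aR)-9-[(tert-butyldimethylsilyl)oxy]-3-[(ethylsulfanyl)methyl]-4,5,6-trihydroxy-6,10-dimethyl-3a,4,5,6,8,9-hexahydrocyclodeca[b]furan-2,7(3H,11aH)-dione; 20 (E)-2-methylbut-2-enoyl chloride (tigloyl chloride)
Product: 21 (3S,3aS,4S,5S,6S,9S,10Z,11aR)-9-[(tert-butyldimethylsilyl)oxy]-3-[(ethylsulfanyl)methyl]-5,6-dihydroxy-6,10-dimethyl-2,7-dioxo-2,3,3a,4,5,6,7,8,9,11a-decahydrocyclodeca[b]furan-4-yl (2E)-2-methylbut-2-enoate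
Conditions: 20 (1.2 equiv), pyridine, 4-(dimethylamino)pyridine (5 mol %), CH2Cl2, −20 °C
Reagents that add atoms: none
Why: Nucleophile-catalysed acylation goes to C8–OH because C9–OH is neopentyl-like beside the quaternary C10 and C10–OH is tertiary; no stereocentre changes.

Step 14
Reactants: 21 (3S,3aS,4S,5S,6S,9S,10Z,11aR)-9-[(tert-butyldimethylsilyl)oxy]-3-[(ethylsulfanyl)methyl]-5,6-dihydroxy-6,10-dimethyl-2,7-dioxo-2,3,3a,4,5,6,7,8,9,11a-decahydrocyclodeca[b]furan-4-yl (2E)-2-methylbut-2-enoate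
Product: 22 (3S,3aS,4S,5S,6S,9S,10Z,11aR)-3-[(ethylsulfanyl)methyl]-5,6,9-trihydroxy-6,10-dimethyl-2,7-dioxo-2,3,3a,4,5,6,7,8,9,11a-decahydrocyclodeca[b]furan-4-yl (2E)-2-methylbut-2-enoate
Conditions: HF·pyridine, pyridine, THF, 0 °C to rt
Reagents that add atoms: none
Why: Buffered fluoride desilylation of the allylic TBS ether under weakly acidic conditions that avoid tiglate migration and retro-aldol of the β-hydroxy ketone.

Step 15
Reactants: 22 (3S,3aS,4S,5S,6S,9S,10Z,11aR)-3-[(ethylsulfanyl)methyl]-5,6,9-trihydroxy-6,10-dimethyl-2,7-dioxo-2,3,3a,4,5,6,7,8,9,11a-decahydrocyclodeca[b]furan-4-yl (2E)-2-methylbut-2-enoate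
Product: 24 (3aS,4S,5S,6S,9S,10Z,11aR)-5,6,9-trihydroxy-6,10-dimethyl-3-methylidene-2,7-dioxo-2,3,3a,4,5,6,7,8,9,11a-decahydrocyclodeca[b]furan-4-yl (2E)-2-methylbut-2-enoate (CNP0106709.2), via S-methylsulfonium iodide 23 (not isolated)
Conditions: MeI (excess), MeCN, rt, dark; then aq NaHCO3, EtOAc, rt
Reagents that add atoms: iodomethane (MeI), SMILES CI
Why: S-Methylation gives the sulfonium salt and mild-base E1cB β-elimination regenerates the α-methylene lactone (reverse of the thiol protection), removing the temporary C11 stereocentre.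

## Compound list

1 | 3-[(tert-butyldimethylsilyl)oxy]propanal | O=CCCO[Si](C)(C)C(C)(C)C | starting material
2 | methyl propiolate | C#CC(=O)OC | starting material
3 | methyl (4S)-6-[(tert-butyldimethylsilyl)oxy]-4-hydroxyhex-2-ynoate | COC(=O)C#C[C@@H](O)CCO[Si](C)(C)C(C)(C)C | intermediate
4 | methyl (4S)-4,6-bis[(tert-butyldimethylsilyl)oxy]hex-2-ynoate | COC(=O)C#C[C@@H](O[Si](C)(C)C(C)(C)C)CCO[Si](C)(C)C(C)(C)C | intermediate
5 | methyl (2Z,4S)-4,6-bis[(tert-butyldimethylsilyl)oxy]-3-methylhex-2-enoate | COC(=O)/C=C(/C)[C@@H](O[Si](C)(C)C(C)(C)C)CCO[Si](C)(C)C(C)(C)C | intermediate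
6 | (2Z,4S)-4,6-bis[(tert-butyldimethylsilyl)oxy]-3-methylhex-2-en-1-ol | OC/C=C(/C)[C@@H](O[Si](C)(C)C(C)(C)C)CCO[Si](C)(C)C(C)(C)C | intermediate
7 | (2Z,4S)-4,6-bis[(tert-butyldimethylsilyl)oxy]-3-methylhex-2-enal | O=C/C=C(/C)[C@@H](O[Si](C)(C)C(C)(C)C)CCO[Si](C)(C)C(C)(C)C | intermediate
8 | itaconic anhydride (3-methylideneoxolane-2,5-dione) | C=C1CC(=O)OC1=O | starting material
9 | (4S)-4-benzyl-1,3-oxazolidin-2-one | O=C1N[C@@H](Cc2ccccc2)CO1 | starting material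
10 | lithium 4-[(4S)-4-benzyl-2-oxo-1,3-oxazolidin-3-yl]-2-methylidene-4-oxobutanoate | [Li+].[O-]C(=O)C(=C)CC(=O)N1[C@@H](Cc2ccccc2)COC1=O | intermediate (not isolated)
11 | methyl 4-[(4S)-4-benzyl-2-oxo-1,3-oxazolidin-3-yl]-2-methylidene-4-oxobutanoate | COC(=O)C(=C)CC(=O)N1[C@@H](Cc2ccccc2)COC1=O | intermediate
12 | methyl (3S,4R,5Z,7S)-3-{[(4S)-4-benzyl-2-oxo-1,3-oxazolidin-3-yl]carbonyl}-7,9-bis[(tert-butyldimethylsilyl)oxy]-4-hydroxy-6-methyl-2-methylidenenon-5-enoate | COC(=O)C(=C)[C@@H]([C@H](O)/C=C(/C)[C@@H](O[Si](C)(C)C(C)(C)C)CCO[Si](C)(C)C(C)(C)C)C(=O)N1[C@@H](Cc2ccccc2)COC1=O | intermediate (not isolated)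
13 | (4S)-4-benzyl-3-{[(2R,3S)-2-[(1Z,3S)-3-[(tert-butyldimethylsilyl)oxy]-5-hydroxy-2-methylpent-1-en-1-yl]-4-methylidene-5-oxooxolan-3-yl]carbonyl}-1,3-oxazolidin-2-one | C=C1C(=O)O[C@H](/C=C(/C)[C@@H](O[Si](C)(C)C(C)(C)C)CCO)[C@H]1C(=O)N2[C@@H](Cc3ccccc3)COC2=O | intermediate
14 | S-ethyl (2R,3S,4S)-2-[(1Z,3S)-3-[(tert-butyldimethylsilyl)oxy]-5-hydroxy-2-methylpent-1-en-1-yl]-4-[(ethylsulfanyl)methyl]-5-oxooxolane-3-carbothioate | CCSC[C@@H]1C(=O)O[C@H](/C=C(/C)[C@@H](O[Si](C)(C)C(C)(C)C)CCO)[C@H]1C(=O)SCC | intermediate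
15 | (2R,3S,4S)-2-[(1Z,3S)-3-[(tert-butyldimethylsilyl)oxy]-5-hydroxy-2-methylpent-1-en-1-yl]-4-[(ethylsulfanyl)methyl]-5-oxooxolane-3-carbaldehyde | CCSC[C@@H]1C(=O)O[C@H](/C=C(/C)[C@@H](O[Si](C)(C)C(C)(C)C)CCO)[C@H]1C=O | intermediate
16 | hydroxyacetone (1-hydroxypropan-2-one) | CC(=O)CO | starting material
17 | (3S,4R,5R)-5-[(1Z,3S)-3-[(tert-butyldimethylsilyl)oxy]-5-hydroxy-2-methylpent-1-en-1-yl]-4-[(1S,2S)-1,2-dihydroxy-3-oxobutyl]-3-[(ethylsulfanyl)methyl]oxolan-2-one | CCSC[C@@H]1C(=O)O[C@H](/C=C(/C)[C@@H](O[Si](C)(C)C(C)(C)C)CCO)[C@H]1[C@H](O)[C@H](O)C(C)=O | intermediate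
18 | (3S,4Z)-3-[(tert-butyldimethylsilyl)oxy]-5-[(2R,3R,4S)-3-[(1S,2S)-1,2-dihydroxy-3-oxobutyl]-4-[(ethylsulfanyl)methyl]-5-oxooxolan-2-yl]-4-methylpent-4-enal | CCSC[C@@H]1C(=O)O[C@H](/C=C(/C)[C@@H](O[Si](C)(C)C(C)(C)C)CC=O)[C@H]1[C@H](O)[C@H](O)C(C)=O | intermediate
19 | (3S,3aR,4S,5S,6S,9S,10Z,11aR)-9-[(tert-butyldimethylsilyl)oxy]-3-[(ethylsulfanyl)methyl]-4,5,6-trihydroxy-6,10-dimethyl-3a,4,5,6,8,9-hexahydrocyclodeca[b]furan-2,7(3H,11aH)-dione | CCSC[C@@H]1C(=O)O[C@@H]2/C=C(/C)[C@@H](O[Si](C)(C)C(C)(C)C)CC(=O)[C@@](C)(O)[C@@H](O)[C@@H](O)[C@@H]12 | intermediate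
20 | (E)-2-methylbut-2-enoyl chloride (tigloyl chloride) | C/C=C(\C)C(Cl)=O | starting material
21 | (3S,3aS,4S,5S,6S,9S,10Z,11aR)-9-[(tert-butyldimethylsilyl)oxy]-3-[(ethylsulfanyl)methyl]-5,6-dihydroxy-6,10-dimethyl-2,7-dioxo-2,3,3a,4,5,6,7,8,9,11a-decahydrocyclodeca[b]furan-4-yl (2E)-2-methylbut-2-enoate | CCSC[C@@H]1C(=O)O[C@@H]2/C=C(/C)[C@@H](O[Si](C)(C)C(C)(C)C)CC(=O)[C@@](C)(O)[C@@H](O)[C@@H](OC(=O)/C(C)=C/C)[C@@H]12 | intermediate
22 | (3S,3aS,4S,5S,6S,9S,10Z,11aR)-3-[(ethylsulfanyl)methyl]-5,6,9-trihydroxy-6,10-dimethyl-2,7-dioxo-2,3,3a,4,5,6,7,8,9,11a-decahydrocyclodeca[b]furan-4-yl (2E)-2-methylbut-2-enoate | CCSC[C@@H]1C(=O)O[C@@H]2/C=C(/C)[C@@H](O)CC(=O)[C@@](C)(O)[C@@H](O)[C@@H](OC(=O)/C(C)=C/C)[C@@H]12 | intermediate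
23 | ethyl(methyl){[(3S,3aS,4S,5S,6S,9S,10Z,11aR)-5,6,9-trihydroxy-6,10-dimethyl-4-{[(2E)-2-methylbut-2-enoyl]oxy}-2,7-dioxo-2,3,3a,4,5,6,7,8,9,11a-decahydrocyclodeca[b]furan-3-yl]methyl}sulfonium iodide | CC[S+](C)C[C@@H]1C(=O)O[C@@H]2/C=C(/C)[C@@H](O)CC(=O)[C@@](C)(O)[C@@H](O)[C@@H](OC(=O)/C(C)=C/C)[C@@H]12.[I-] | intermediate (not isolated)
24 | (3aS,4S,5S,6S,9S,10Z,11aR)-5,6,9-trihydroxy-6,10-dimethyl-3-methylidene-2,7-dioxo-2,3,3a,4,5,6,7,8,9,11a-decahydrocyclodeca[b]furan-4-yl (2E)-2-methylbut-2-enoate | C=C1C(=O)O[C@@H]2/C=C(/C)[C@@H](O)CC(=O)[C@@](C)(O)[C@@H](O)[C@@H](OC(=O)/C(C)=C/C)[C@@H]12 | target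

## Step count and risks

Total step count: 15. Longest linear sequence: 14 steps (steps 1–5, then 7–15); step 6 is the one-step side branch to imide 11.

The three steps most likely to fail:

**Step 12 (ten-membered benzoin ring closure).** The ring closure may be thermodynamically unfavourable, and the free C8–OH can translactonise under base. The fallback closes the same bond by a ketyl (pinacol) coupling, sets out from 17 and returns at 19. Triol 17 is treated with 2,2-dimethoxypropane and pyridinium p-toluenesulfonate to give the C8/C9 acetonide F1. The primary alcohol is oxidised with TEMPO/PhI(OAc)2 to acetonide keto-aldehyde F2. SmI2 (THF, t-BuOH, −78 °C, high dilution) reduces the aldehyde to its ketyl, which adds to the C10 ketone and gives the macrocyclic C1,C10-diol F3. Dess–Martin periodinane oxidises the secondary C1 carbinol to the acetonide-protected α-ketol F4. Aqueous acetic acid (80%, rt) removes the acetonide and delivers 19.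

**Step 13 (site-selective tigloylation of triol 19).** Selectivity between C8–OH and C9–OH rests on sterics only. The fallback acylates before ring closure on a mono-silylated diol, sets out from 18 and returns at 22. Et3SiCl/imidazole at −40 °C silylates the more acidic, less hindered α-ketol hydroxyl of 18 to give the 9-O-triethylsilyl ether F5. Tigloyl chloride/4-(dimethylamino)pyridine can then only acylate C8–OH and gives the 8-O-tigloyl keto-aldehyde F6. The benzoin conditions of step 12 close the ring to the macrocyclic 9-O-triethylsilyl tiglate F7. HF·pyridine removes both silyl groups and gives 22.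

**Step 10 (late proline aldol on a complex aldehyde).** Yield and facial match with the C7 centre are uncertain. The fallback builds the ketol in two stages, sets out from 15 and returns at 17. L-Proline-catalysed aldol of 15 with acetone (the most robust variant) gives the β-hydroxy methyl ketone F8. D-Proline-catalysed α-aminoxylation with nitrosobenzene at the C9 methylene gives the 9-O-anilino derivative F9. Zn/AcOH cleaves the N–O bond and gives 17.

## Further compounds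

F1 | step 12 | C8/C9 acetonide of triol 17 (cis-4,5-disubstituted 2,2-dimethyl-1,3-dioxolane) | CCSC[C@@H]1C(=O)O[C@H](/C=C(/C)[C@@H](O[Si](C)(C)C(C)(C)C)CCO)[C@H]1[C@@H]2OC(C)(C)O[C@@H]2C(C)=O
F2 | step 12 | C8/C9 acetonide of seco keto-aldehyde 18 | CCSC[C@@H]1C(=O)O[C@H](/C=C(/C)[C@@H](O[Si](C)(C)C(C)(C)C)CC=O)[C@H]1[C@@H]2OC(C)(C)O[C@@H]2C(C)=O
F3 | step 12 | macrocyclic C1,C10-diol (pinacol product, either C1 epimer) with C8/C9 acetonide | CCSC[C@@H]1C(=O)O[C@@H]2/C=C(/C)[C@@H](O[Si](C)(C)C(C)(C)C)CC(O)[C@@](C)(O)[C@H]3OC(C)(C)O[C@H]3[C@@H]12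
F4 | step 12 | C8/C9 acetonide of macrocyclic α-ketol 19 | CCSC[C@@H]1C(=O)O[C@@H]2/C=C(/C)[C@@H](O[Si](C)(C)C(C)(C)C)CC(=O)[C@@](C)(O)[C@H]3OC(C)(C)O[C@H]3[C@@H]12
F5 | step 13 | 9-O-triethylsilyl ether of seco keto-aldehyde 18 | CCSC[C@@H]1C(=O)O[C@H](/C=C(/C)[C@@H](O[Si](C)(C)C(C)(C)C)CC=O)[C@H]1[C@H](O)[C@H](O[Si](CC)(CC)CC)C(C)=O
F6 | step 13 | 8-O-tigloyl-9-O-triethylsilyl seco keto-aldehyde | CCSC[C@@H]1C(=O)O[C@H](/C=C(/C)[C@@H](O[Si](C)(C)C(C)(C)C)CC=O)[C@H]1[C@H](OC(=O)/C(C)=C/C)[C@H](O[Si](CC)(CC)CC)C(C)=O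
F7 | step 13 | 9-O-triethylsilyl ether of macrocyclic tiglate 21 | CCSC[C@@H]1C(=O)O[C@@H]2/C=C(/C)[C@@H](O[Si](C)(C)C(C)(C)C)CC(=O)[C@@](C)(O)[C@@H](O[Si](CC)(CC)CC)[C@@H](OC(=O)/C(C)=C/C)[C@@H]12
F8 | step 10 | acetone aldol adduct of 15 (C8 carbinol, C9 methylene, C10 methyl ketone) | CCSC[C@@H]1C(=O)O[C@H](/C=C(/C)[C@@H](O[Si](C)(C)C(C)(C)C)CCO)[C@H]1[C@H](O)CC(C)=O
F9 | step 10 | 9-O-(phenylamino) derivative of diol 17 | CCSC[C@@H]1C(=O)O[C@H](/C=C(/C)[C@@H](O[Si](C)(C)C(C)(C)C)CCO)[C@H]1[C@H](O)[C@H](ONc2ccccc2)C(C)=O
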